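The atoms are numbered as follows. C2 is the acetal carbon and C1 its neighbour. C5 is the allylic ring-fusion CH. C6 and C7 are the cyclopropane CH groups, followed by C8 and C9. C10 is the carbinol carbon and C11 the quaternary cyclopropane carbon. The cycloheptane ring is cut at C1–C10 and at C6–C7, the edge it shares with the cyclopropane. This leaves a three-carbon (C1–C5–C6) and a four-carbon (C7–C10) unit, a (4+3) retron. The precursors are furan and an acyclic E-vinyldiazoacetate carrying C11 as a malonyl group. Its rhodium carbenoid cyclopropanates furan and the divinylcyclopropane undergoes Cope rearrangement, forming both bonds and three stereocentres. The temporary C1–C9 bond is lost. The oxygen bridge later leaves C7 and remains as the C10 hydroxyl.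

Key step: step 4

Assumption: Rh2(S-DOSP)4 is taken to give the enantiomer drawn. If the sense of induction is the opposite, Rh2(R-DOSP)4 is used and nothing else changes.

Step 1
Reactants: 1 triethyl methanetricarboxylate; 2 ethyl (E)-4-bromobut-2-enoate
Product: 3 tetraethyl (E)-but-3-ene-1,1,1,4-tetracarboxylate
Conditions: NaH, DMF, 0 to 50 °C
Reagents that add atoms: none
Why: SN2 alkylation of the soft tricarboxylate carbanion at the primary allylic bromide; the third ester leaves no acidic C11–H, so the next step can address the crotonate part alone.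

Step 2
Reactants: 3 tetraethyl (E)-but-3-ene-1,1,1,4-tetracarboxylate
Product: 4 tetraethyl (E)-4-diazobut-2-ene-1,1,1,4-tetracarboxylate
Conditions: 4-acetamidobenzenesulfonyl azide, DBU, MeCN, 0 °C to rt
Reagents that add atoms: 4-acetamidobenzenesulfonyl azide CC(=O)Nc1ccc(cc1)S(=O)(=O)N=[N+]=[N-]
Why: Regitz diazo transfer in the deconjugative mode: DBU removes a gamma proton at C6, the dienolate attacks the azide through its alpha carbon C1, and loss of the sulfonamide gives the conjugated E-vinyldiazoacetate.

Step 3
Reactants: 4 tetraethyl (E)-4-diazobut-2-ene-1,1,1,4-tetracarboxylate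
Product: 5 diethyl 2-[(E)-3-diazo-4-ethoxy-4-oxobut-1-enyl]malonate
Conditions: NaOEt (1 equiv), EtOH, 0 °C; then AcOH
Reagents that add atoms: none
Why: Retro-Claisen de-ethoxycarbonylation: ethoxide adds to one of the three crowded geminal esters and expels the malonate anion, which is protonated at C11 on quenching, while the diazo ester is inert to alkoxide.

Step 4
Reactants: 5 diethyl 2-[(E)-3-diazo-4-ethoxy-4-oxobut-1-enyl]malonate; 6 furan
Product: 8 ethyl 4-endo-[bis(ethoxycarbonyl)methyl]-8-oxabicyclo[3.2.1]octa-2,6-diene-2-carboxylate, via cis-divinylcyclopropane 7 (not isolated)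
Conditions: Rh2(S-DOSP)4 (1 mol %), furan (5 equiv), hexanes, slow addition of 5, −20 °C to rt
Reagents that add atoms: none
Why: Loss of N2 from 5 gives a donor/acceptor rhodium vinylcarbenoid whose carbene carbon C1 adds across the C9=C10 bond of furan in a concerted asynchronous [2+1] step, and the cis-divinylcyclopropane 7 then undergoes a boat-type [3,3] Cope shift that joins the vinyl terminus C6 to furan carbon C7 and cleaves the temporary C1–C9 bond, driven by release of cyclopropane strain. This is the tandem cyclopropanation/Cope rearrangement (formal (4+3) cycloaddition) of vinyldiazoacetates with furans. The three-membered ring closes by carbene [2+1] addition, and the seven-membered carbocycle, bridged by the furan oxygen, closes by the pericyclic [3,3] shift. The configuration at C10, and with it C7, is fixed in the cyclopropanation by the chiral prolinate ligands; the vinyl group ends cis to the dihydrofuran ring, as is usual for donor/acceptor carbenoids; and the obligatory boat transition state translates the E geometry of C5=C6 into an endo malonyl group at C6, anti to the oxygen bridge. The step needs cyclopropanation rather than zwitterionic ring opening of furan, which the non-polar solvent favours, and furan is symmetric, so no regiochemical question arises.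

Step 5
Reactants: 8 ethyl 4-endo-[bis(ethoxycarbonyl)methyl]-8-oxabicyclo[3.2.1]octa-2,6-diene-2-carboxylate
Product: 9 ethyl 4-endo-[bis(ethoxycarbonyl)methyl]-3-exo-isopropenyl-8-oxabicyclo[3.2.1]oct-6-ene-2-exo-carboxylate
Conditions: isopropenylmagnesium bromide (3 equiv), CuBr·SMe2 (20 mol %), THF, −78 to −40 °C; then CF3CO2H, −78 °C
Reagents that add atoms: isopropenylmagnesium bromide CC(=C)[Mg]Br
Why: Copper-catalysed conjugate addition (the first equivalent only deprotonates the malonate): the nucleophile enters C5 from the convex exo face syn to the oxygen bridge, and the enolate is protonated kinetically at C1 from the then less hindered endo face, which places the ester exo and cis to the isopropenyl group.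

Step 6
Reactants: 9 ethyl 4-endo-[bis(ethoxycarbonyl)methyl]-3-exo-isopropenyl-8-oxabicyclo[3.2.1]oct-6-ene-2-exo-carboxylate
Product: 11 triethyl 4-(tert-butyldimethylsilyloxy)-2-isopropenylbicyclo[5.1.0]oct-5-ene-3,8,8-tricarboxylate (substituents at positions 2 3 4 mutually cis and anti to C8), via silyl ketene acetal 10 (not isolated)
Conditions: TBSOTf (2.5 equiv), Et3N (3 equiv), CH2Cl2, −78 to 0 °C
Reagents that add atoms: tert-butyldimethylsilyl trifluoromethanesulfonate CC(C)(C)[Si](C)(C)OS(=O)(=O)C(F)(F)F
Why: Proposed new method: TBSOTf/Et3N converts the malonate into ketene acetal 10 and silylates the bridging oxygen; the equatorial endo C11 lies antiperiplanar to the allylic C7–O bond, so a 3-exo-tet SN2 displacement with inversion at C7 closes the cyclopropane, opens the strained bridge and leaves the oxygen on C10 as its TBS ether, with the new Si–O bond and the consumed ketene acetal paying for the ring strain; the closest known reactions are the silyl triflate/amine-induced eliminative opening of 8-oxabicyclo[3.2.1]octenones through their silyl enol ethers and the 3-exo-tet closure of malonates that carry a gamma leaving group.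

Step 7
Reactants: 11 triethyl 4-(tert-butyldimethylsilyloxy)-2-isopropenylbicyclo[5.1.0]oct-5-ene-3,8,8-tricarboxylate
Product: 12 the corresponding 3,8,8-tris(hydroxymethyl) compound (triol)
Conditions: LiAlH4, THF, 0 °C
Reagents that add atoms: none
Why: Hydride reduction of all three esters to primary alcohols; the silyl ether, both alkenes and the cyclopropane are not affected and no stereocentre is touched.

Step 8
Reactants: 12 triol
Product: 13 spiro-acetonide of the geminal C11 diol with free C2–OH
Conditions: 2,2-dimethoxypropane, PPTS (cat.), CH2Cl2, rt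
Reagents that add atoms: 2,2-dimethoxypropane COC(C)(C)OC
Why: Acid-catalysed transketalisation; only the geminal CH2OH pair can form a six-membered 1,3-dioxane, because the possible partner of C2–OH (the C10 oxygen) is silylated.

Step 9
Reactants: 13 spiro-acetonide
Product: 14 C10 enone (C8=C9 conjugated with C10=O)
Conditions: DDQ, CH2Cl2/pH 7 buffer, 0 °C to rt
Reagents that add atoms: none
Why: Oxidative desilylation of an electron-rich allylic silyl ether: DDQ abstracts hydride from C10, and the silyloxocarbenium ion loses its silyl group to water to give the enone directly.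

Step 10
Reactants: 14 C10 enone
Product: 15 saturated C10 ketone
Conditions: [(Ph3P)CuH]6, toluene, rt; then H2O
Reagents that add atoms: none
Why: 1,4-Hydrocupration of the enone; the isolated 1,1-disubstituted alkene is inert, and the polar non-radical pathway keeps the cyclopropane at the beta carbon closed.

Step 11
Reactants: 15 saturated C10 ketone
Product: 16 C10 tertiary alcohol (OH cis to the C1 side chain and methyl on the cyclopropane face)
Conditions: MeLi, CeCl3, THF, −78 °C
Reagents that add atoms: methyllithium [Li]C
Why: 1,2-Addition of the weakly basic organocerium reagent, expected anti to the neighbouring C1 side chain (present as its alkoxide), which sets C10 with OH cis to C2 and avoids enolisation and epimerisation at C1.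

Step 12
Reactants: 16 C10 tertiary alcohol
Product: 17 allylic alcohol (isopropenyl CH3 converted into CH2OH)
Conditions: SeO2 (cat.), t-BuOOH, CH2Cl2, 0 °C to rt
Reagents that add atoms: tert-butyl hydroperoxide CC(C)(C)OO; selenium dioxide O=[Se]=O
Why: Allylic oxidation by ene reaction and [2,3]-sigmatropic shift; the exposed methyl group should react in preference to the hindered tertiary C5–H.

Step 13
Reactants: 17 allylic alcohol
Product: 18 dialdehyde (C2 aldehyde and 2-substituted acrolein at C5)
Conditions: DMP (2.5 equiv), NaHCO3, CH2Cl2, 0 °C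
Reagents that add atoms: none
Why: Periodinane oxidation of the primary and the allylic alcohol; the tertiary alcohol cannot react, and the buffer guards against retro-aldol cleavage and epimerisation at C1.

Step 14
Reactants: 18 dialdehyde
Product: 20 tetracyclic lactol (oxepane and 2-hydroxy-3,4-dihydropyran closed), via diol dialdehyde 19 (not isolated)
Conditions: Dowex 50W (H+ form), THF/H2O, rt; filter; Et3N (0.2 equiv), CH2Cl2, rt
Reagents that add atoms: none
Why: Ketal hydrolysis frees 19, in which only the endo CH2OH (cis to C5 on the cyclopropane) reaches the enal and adds in an oxa-Michael reaction that closes the oxepane and makes C11 stereogenic; the enol oxygen so formed adds to the C2 aldehyde to give the cis-fused enol hemiacetal.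

Step 15
Reactants: 20 tetracyclic lactol
Product: 21 target CNP0250836.3
Conditions: Ac2O, pyridine, DMAP (cat.), CH2Cl2, 0 °C
Reagents that add atoms: acetic anhydride CC(=O)OC(C)=O
Why: Acetylation of the primary alcohol and of the equilibrating lactol, which should be trapped as the anomerically stabilised acetate trans to the C1–C10 bond, while the hindered tertiary alcohol stays free.

Compound list
1 | triethyl methanetricarboxylate | CCOC(=O)C(C(=O)OCC)C(=O)OCC | starting material
2 | ethyl (E)-4-bromobut-2-enoate | CCOC(=O)/C=C/CBr | starting material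
3 | tetraethyl (E)-but-3-ene-1,1,1,4-tetracarboxylate | CCOC(=O)/C=C/CC(C(=O)OCC)(C(=O)OCC)C(=O)OCC | intermediate
4 | tetraethyl (E)-4-diazobut-2-ene-1,1,1,4-tetracarboxylate | CCOC(=O)C(=[N+]=[N-])/C=C/C(C(=O)OCC)(C(=O)OCC)C(=O)OCC | intermediate
5 | diethyl 2-[(E)-3-diazo-4-ethoxy-4-oxobut-1-enyl]malonate | CCOC(=O)C(=[N+]=[N-])/C=C/C(C(=O)OCC)C(=O)OCC | intermediate
6 | furan | c1ccoc1 | starting material
7 | ethyl 6-[(E)-3,3-bis(ethoxycarbonyl)prop-1-enyl]-2-oxabicyclo[3.1.0]hex-3-ene-6-carboxylate, alkenyl group cis to the dihydrofuran ring (not isolated) | CCOC(=O)[C@@]1(/C=C/C(C(=O)OCC)C(=O)OCC)[C@@H]2C=CO[C@H]12 | intermediate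
8 | ethyl 4-endo-[bis(ethoxycarbonyl)methyl]-8-oxabicyclo[3.2.1]octa-2,6-diene-2-carboxylate | CCOC(=O)C1=C[C@@H](C(C(=O)OCC)C(=O)OCC)[C@H]2C=C[C@@H]1O2 | intermediate
9 | ethyl 4-endo-[bis(ethoxycarbonyl)methyl]-3-exo-isopropenyl-8-oxabicyclo[3.2.1]oct-6-ene-2-exo-carboxylate | CCOC(=O)[C@@H]1[C@H](C(C)=C)[C@@H](C(C(=O)OCC)C(=O)OCC)[C@H]2C=C[C@@H]1O2 | intermediate
10 | TBS ketene acetal of the malonate unit of 9 (not isolated) | CCOC(=O)[C@@H]1[C@H](C(C)=C)[C@@H](C(C(=O)OCC)=C(OCC)O[Si](C)(C)C(C)(C)C)[C@H]2C=C[C@@H]1O2 | intermediate
11 | triethyl 4-(tert-butyldimethylsilyloxy)-2-isopropenylbicyclo[5.1.0]oct-5-ene-3,8,8-tricarboxylate, 2-, 3- and 4-substituents cis to each other and anti to C8 | CCOC(=O)[C@@H]1[C@H](C(C)=C)[C@@H]2[C@H](C=C[C@@H]1O[Si](C)(C)C(C)(C)C)C2(C(=O)OCC)C(=O)OCC | intermediate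
12 | 3,8,8-tris(hydroxymethyl) analogue of 11 (triol) | OC[C@@H]1[C@H](C(C)=C)[C@@H]2[C@H](C=C[C@@H]1O[Si](C)(C)C(C)(C)C)C2(CO)CO | intermediate
13 | spiro-acetonide of 12 (1,3-dioxane on C11, C2–OH free) | OC[C@@H]1[C@H](C(C)=C)[C@@H]2[C@H](C=C[C@@H]1O[Si](C)(C)C(C)(C)C)C23COC(C)(C)OC3 | intermediate
14 | C10 enone | OC[C@@H]1[C@H](C(C)=C)[C@@H]2[C@H](C=CC1=O)C23COC(C)(C)OC3 | intermediate
15 | saturated C10 ketone | OC[C@@H]1[C@H](C(C)=C)[C@@H]2[C@H](CCC1=O)C23COC(C)(C)OC3 | intermediate
16 | C10 methyl carbinol, OH cis to the C1 side chain | OC[C@@H]1[C@H](C(C)=C)[C@@H]2[C@H](CC[C@]1(C)O)C23COC(C)(C)OC3 | intermediate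
17 | allylic alcohol, 2-(hydroxymethyl)vinyl group on C5 | OC[C@@H]1[C@H](C(=C)CO)[C@@H]2[C@H](CC[C@]1(C)O)C23COC(C)(C)OC3 | intermediate
18 | dialdehyde acetonide | O=C[C@@H]1[C@H](C(=C)C=O)[C@@H]2[C@H](CC[C@]1(C)O)C23COC(C)(C)OC3 | intermediate
19 | diol dialdehyde (not isolated) | O=C[C@@H]1[C@H](C(=C)C=O)[C@@H]2[C@H](CC[C@]1(C)O)C2(CO)CO | intermediate
20 | tetracyclic lactol (bis-deacetyl target) | OC[C@@]12COCC3=CO[C@H](O)[C@@H]4[C@H]3[C@@H]1[C@@H]2CC[C@]4(C)O | intermediate
21 | CNP0250836.3 | CC(=O)OC[C@@]12COCC3=CO[C@H](OC(C)=O)[C@@H]4[C@H]3[C@@H]1[C@@H]2CC[C@]4(C)O | target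

Total step count: 15. Longest linear sequence: 15 steps (from 1 or 2 to 21).

Steps most likely to fail

Step 6 (new method).
- What may go wrong: the silylated bridge may ionise to an allyl cation that is captured at the remote allyl terminus, or the bridge may simply not open.
- Fallback (from 9, back at 11): Me3SiI (from Me3SiCl and NaI, MeCN, −20 °C), a standard ether cleavage, should open the allylic bridge to the allylic iodide F1.
- The C7 epimers of this iodide interconvert by iodide exchange. The one with iodine anti to the malonyl group is drawn.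
- DBU then closes the ring by an ordinary 3-exo-tet malonate alkylation to the cyclopropane trimethylsilyl ether F2.
- Dilute citric acid in EtOH gives the C10 alcohol F3, and TBSCl/imidazole gives 11.

Step 14.
- What may go wrong: the tertiary C10 hydroxyl may add to the enal in competition with the endo CH2OH through a six-membered closure, and hemiacetals may hold the material back.
- Fallback (from 16, back at 21): the carbinol is masked. Et3SiOTf/2,6-lutidine gives the bis(triethylsilyl) ether F4.
- SeO2/t-BuOOH gives the allylic alcohol F5.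
- Swern oxidation, which also converts primary triethylsilyl ethers into aldehydes, gives the silyl-protected dialdehyde F6.
- CeCl3·7H2O/oxalic acid in MeCN removes the acetonide, and Et3N then triggers the cascade to the silyl-protected lactol F7.
- Ac2O/pyridine gives the silyl-protected diacetate F8, and HF·pyridine gives 21.

Step 11.
- What may go wrong: poor facial selectivity of the methyl addition, or enolisation with epimerisation at C1.
- Fallback (from 15, back at 16): the oxygen, rather than the carbon, is delivered under control of the C2 hydroxyl.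
- Wittig methylenation (Ph3P=CH2, THF) gives the exocyclic alkene F9.
- VO(acac)2/t-BuOOH epoxidation, directed by the homoallylic C2–OH to its own face, gives the spiro-epoxide F10.
- LiAlH4 opens F10 at the CH2 terminus to give 16.

Further compounds
F1 | step 6 | allylic iodide with C10 OTMS (iodine anti to the malonyl group) | CCOC(=O)[C@@H]1[C@H](C(C)=C)[C@@H](C(C(=O)OCC)C(=O)OCC)[C@H](I)C=C[C@@H]1O[Si](C)(C)C
F2 | step 6 | cyclopropane trimethylsilyl ether (TMS analogue of 11) | CCOC(=O)[C@@H]1[C@H](C(C)=C)[C@@H]2[C@H](C=C[C@@H]1O[Si](C)(C)C)C2(C(=O)OCC)C(=O)OCC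
F3 | step 6 | C10 alcohol (desilylated 11) | CCOC(=O)[C@@H]1[C@H](C(C)=C)[C@@H]2[C@H](C=C[C@@H]1O)C2(C(=O)OCC)C(=O)OCC
F4 | step 14 | bis(triethylsilyl) ether of 16 | CC[Si](CC)(CC)OC[C@@H]1[C@H](C(C)=C)[C@@H]2[C@H](CC[C@]1(C)O[Si](CC)(CC)CC)C23COC(C)(C)OC3
F5 | step 14 | allylic alcohol derived from F4 | CC[Si](CC)(CC)OC[C@@H]1[C@H](C(=C)CO)[C@@H]2[C@H](CC[C@]1(C)O[Si](CC)(CC)CC)C23COC(C)(C)OC3
F6 | step 14 | silyl-protected dialdehyde (C10 OTES analogue of 18) | O=C[C@@H]1[C@H](C(=C)C=O)[C@@H]2[C@H](CC[C@]1(C)O[Si](CC)(CC)CC)C23COC(C)(C)OC3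
F7 | step 14 | silyl-protected lactol (C10 OTES analogue of 20) | OC[C@@]12COCC3=CO[C@H](O)[C@@H]4[C@H]3[C@@H]1[C@@H]2CC[C@]4(C)O[Si](CC)(CC)CC
F8 | step 14 | silyl-protected diacetate (C10 OTES analogue of 21) | CC(=O)OC[C@@]12COCC3=CO[C@H](OC(C)=O)[C@@H]4[C@H]3[C@@H]1[C@@H]2CC[C@]4(C)O[Si](CC)(CC)CC
F9 | step 11 | exocyclic alkene (C10=CH2) | OC[C@@H]1[C@H](C(C)=C)[C@@H]2[C@H](CCC1=C)C23COC(C)(C)OC3
F10 | step 11 | spiro-epoxide at C10 (oxygen cis to the C1 side chain) | OC[C@@H]1[C@H](C(C)=C)[C@@H]2[C@H](CC[C@@]14CO4)C23COC(C)(C)OC3
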